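The ratio to watch is side product over target: the share of target asked for (the selectivity) is one divided by one plus that ratio.

all flasks: starting material 0.050 M

| flask | second substrate | free enzyme | added ligand | temperature | remark | time |
|---|---|---|---|---|---|---|
| autumn | 2 equiv | 0.0067 mol% | 5 µM | 0 °C | run made earlier |  |
| midnight | 2 equiv | 0.015 mol% | 5 µM | 15 °C | run made earlier |  |
| dawn | 2 equiv | 0.01 mol% | 7.5 µM | 0 °C | run made earlier |  |
| Monday's | 2.00 equiv | 0.01 mol% | 5.0 µM | 25 °C |  | 2.5 h |
| Wednesday's | 2.00 equiv | 0.01 mol% | 5.0 µM | 5 °C |  | 2.5 h |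

- autumn (time / h: target / %, side product / %): 0.500: 2.2, 0.2; 1.00: 4.5, 0.9; 1.50: 7.1, 1.5; 3.00: 13.4, 2.4; 6.00: 27.9, 5.9
- midnight (time / h: target / %, side product / %): 0.250: 9.5, 0.4; 0.500: 17.5, 2.6; 0.833: 30.0, 3.6; 1.50: 48.7, 9.2; 3.00: 76.8, 16.9
- dawn (time / h: target / %, side product / %): 0.500: 3.5, 1.0; 1.00: 7.3, 0.8; 1.50: 11.7, 0.3; 3.00: 21.4, 2.4; 6.00: 41.4, 8.4

(standard deviation of a reading: 0.5 percentage points)

- a species is counted by the starting material in it: one side product counts as two

- which flask leads in share of target in all that became target or side product ("all alike" within 1.5 percentage points) (Monday's / Wednesday's / all alike)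
- share of target in all that became target or side product, Monday's
- share of target in all that became target or side product, Wednesday's

Run a flask in slow motion. In the first instants the target readings rise in a nearly straight line. The pace of conversion, target plus side product, reads 0.0830 h⁻¹ of the charge in the dawn run. Scaled to 0.01 mol% of free enzyme, it reads 0.257 h⁻¹ in the midnight run.

In the middle, my reckoning takes side product as formed when target meets starting material, at a rate proportional to both. Integrating along the straight line gives ratio = clock × time × (1 − 2x/3), with x the conversion. At the end, the bracket shrinks as starting material goes.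

The clock, the hourly rise of the ratio while starting material is still at its full charge, reads 0.0481 h⁻¹ at 0 °C and 0.195 h⁻¹ at 15 °C. Carried on as a steady factor per degree, it reads 0.0767 h⁻¹ for Wednesday's and 0.498 h⁻¹ for Monday's.

On my reckoning Wednesday's reaches about 30.3% conversion, so its share is 86.7%. Monday's straight line reaches 137%, more than the charge holds, so I take its conversion as nearly complete, and its share is 70.7%. On this reckoning Wednesday's leads.

The forecast differs: 82% for Monday's and 83.5% for Wednesday's, so all alike, reading the runs as “with no clear effect of temperature or ligand”.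

The flasks give 68.3% for Monday's and 86.3% for Wednesday's, so Wednesday's leads.

    starting material + free enzyme ⇌ starting complex (K = 11.0 L mol⁻¹, k = 1400 L mol⁻¹ s⁻¹, Ea = 36.0 kJ mol⁻¹, ΔH = −34.0 kJ mol⁻¹)
    second substrate + starting complex ⇌ ternary complex (K = 160 L mol⁻¹, k = 400 L mol⁻¹ s⁻¹, Ea = 45.0 kJ mol⁻¹, ΔH = −24.0 kJ mol⁻¹)
    ternary complex → free enzyme + target (k = 2.10 s⁻¹, Ea = 59.0 kJ mol⁻¹)
    free enzyme → unfolded enzyme (k = 1.00 × 10⁻⁵ s⁻¹, Ea = 265 kJ mol⁻¹)
    free enzyme + added ligand ⇌ idle complex, settled at all times (K = 96000 L mol⁻¹, ΔH = 23.0 kJ mol⁻¹)
    starting material + target → side product (k = 0.00260 L mol⁻¹ s⁻¹, Ea = 62.0 kJ mol⁻¹)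
    (constants at 25 °C)

Monday's keeps 7.3% of its starting material at 2.50 h, so its conversion is 92.7%, and the clock of 0.498 h⁻¹ now gives a share of 67.8%. The neighbour with 0.017 mol% of free enzyme ends with 0.61% of its starting material unbound, a conversion of 99.4%. Taking rate as proportional to enzyme and scaling Monday's pace, my reckoning puts that conversion at 1.58 h on its line, and the same clock then gives a share of 79.0%. That neighbour holds 77.3% target and 22.1% side product, a share of 77.8%.

The data are simulated for substances that don't exist.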